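- If each by-product formed holds one more coupling partner as idle adduct A, each turn of the coupling costs two partners: one consumed in making target and by-product, and one held idle.

starting material 0.40 M (fed, over 50 min); coupling partner 0.320 M; time 50 min

- part of the starting material that has reacted at 50 min
- share of free coupling partner in free coupling partner and idle adduct A together, at 50 min

    starting material + coupling partner ⇌ target + by-product (K1 = 3.50, k1 = 0.472 M⁻¹ min⁻¹)
    coupling partner + by-product ⇌ idle adduct A, settled at all times (K2 = 20.7 M⁻¹)
    coupling partner + target ⇌ idle adduct B, settled at all times (K3 = 2.7 M⁻¹)

- The by-product should mostly bind at first, because the binding constant times the partner charge is 6.6, well above one.
- This flask's partner charge, over twice its starting-material charge, gives 40.0%: the two-for-one mark, the part of the charged starting material that can react before two partners per turn have consumed the partner charge.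
- Dosing sets the pace at first: the forward half-life of starting material, with partner as charged, is 4.6 min, shorter than the dosing time of 50 min, so in this flask material should react soon after it enters.
- On this reckoning, control should pass from the feed to the coupling partner, the limiting reagent, charged below the starting material, at about 20.0 min.
- A larger partner charge raises the mark in proportion, and a larger starting-material charge lowers it in proportion. The dosing time moves the crossing but leaves the mark unchanged.
- This reckoning commits to c near the mark and gives no figure for fr.
- The forecast stands above that mark, with 46% and 32%, on the ground that “The partner is quickly tied up by the by-product”.
- The flask gives 45.6% and 32.3%, so c lies 5.6 percentage points above the mark. At 50 min in this flask, 44.6% of the by-product sits in idle adduct A, not the whole of it as the mark assumed.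

- Moved alone up or down by the same factor, the charges of this flask shift c at most as follows, the stronger first: coupling partner (8.5 points), then starting material (7.6 points).
- This flask has nearly come to rest: at ten times the time, c reaches 49.3%, a further 3.7 points. By 500 min, starting material has fallen to 50.7% of its charge and free partner to 9.64% of its own.
- With 0.24 M of starting material, the neighbour flask has a mark of 66.7%. Its computed c is 60.2%, which lies 6.5 points below that mark.

(The constants were drawn at random within sensible limits; what happens was integrated by code.)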